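The runs are calculated with constants of no real substance, and the scatter is random.

A mixture's ratio moves toward the ratio of what is added to it, and that easy step can be tried on this flask, where substrate and other conformer give target and isomer of the product.

- east: substrate 0.38 M; other conformer 0.25 equiv; run made earlier
- flask: substrate 0.25 M; other conformer 0.250 equiv; time 15 h

east run (percent of the substrate and other conformer together charged)

| time / h | target / % | isomer of the product / % |
|---|---|---|
| 0.833 | 8.6 | 9.0 |
| 1.50 | 12.0 | 12.8 |
| 2.50 | 14.1 | 17.8 |
| 3.00 | 14.7 | 18.6 |

(standard deviation of a reading: 0.5 percentage points)

* ratio of target to isomer of the product at 100 s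
* ratio of target to isomer of the product at 15 h



From the first to the last east reading the target gains 6.1 percentage points and the isomer 9.6 points. Their quotient is 0.635, the stream ratio, new target per new isomer over a stretch of a run, which is an averaged selectivity.

Now the question turned round: what has to be true for the ratio to end at 0.5? Even with the whole remainder of the east charge, 66.7%, arriving as these two products, the stream has to run at 0.388, and lower still if less arrives. The east stream reads higher than that. Mixing the remainder in at the read stream gives 0.684, the reckoning here for 15 h, taking the thinner flask to behave like the east run. The east ratio reads 0.956 at 0.833 h and 0.790 at 3.00 h, so the reckoning here puts the flask's ratio at 100 s above the first of these readings.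

The forecast gave 1.05 and 0.5, lower at 15 h than the reckoning here, holding that “the target looks kinetic and the isomer thermodynamic”.

The flask gives 1.61 at 100 s and 0.887 at 15 h.

    substrate ⇌ other conformer (K = 0.340, k = 0.0270 min⁻¹)
    other conformer → isomer of the product (k = 0.0110 min⁻¹)
    substrate + target → side product (k = 0.0450 M⁻¹ min⁻¹)
    substrate → target (k = 0.00470 min⁻¹)
    substrate ⇌ dormant form (K = 1.10, k = 0.0300 min⁻¹)
    target ⇌ isomer of the product (K = 1.10, k = 0.00310 min⁻¹)

The stream ratio read as 0.635 belonged to the east stretch up to 3.00 h; in the flask the same quantity from 7.50 h to 15.0 h is 1.57, and over that stretch the flask's ratio climbs from 0.841. The largest single effect on the flask's ratio at 15 h is the way back from isomer to target: in the run without that step the ratio at 15 h is 0.0814. The neighbour at 0.10 M of substrate starts with neither product and ends with 35.3% target and 38.9% isomer, so its stream ratio over the whole run is 0.907.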